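## The problem

The target **17** is a flavone, a 4H-chromen-4-one in which rings A and C share the C4a–C8a bond and ring B is attached to C2 through the C2–C1' bond. It has no stereocenter, so the whole task is one of substitution pattern and chemoselectivity. Ring A is the ordinary phloroglucinol-type 5,7-diol, whereas ring B carries four contiguous methoxy groups on C2' to C5' and a single hydrogen on C6', a pentasubstituted benzene that electrophilic substitution of simpler arenes reaches only with regiochemical ambiguity. The two phenols of ring A must stay distinguishable from four aryl methyl ethers to the end, so they are masked as benzyl ethers, which leave by hydrogenolysis. Three features are fragile: the γ-pyrone ring C is opened at C2 by hard nucleophiles, the 5-O-benzyl ether peri to the C4 carbonyl is the most acid-labile ether, and any quinone or hydroquinone form of ring B is sensitive to redox reagents and air. The enabling feature is that C2' to C5' form a four-carbon unit whose inner pair C3' and C4' carries ethers and whose outer pair C2' and C5' can be the carbonyls of a 1,4-benzoquinone, which is the carbon–oxygen pattern of dimethyl squarate **9**. The remaining atoms C1' and C6'–H are then the two carbons of an alkyne attached to C2 of the chromone, so ring B can be created on a finished chromone by ring expansion of a squarate adduct.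

## Retrosynthesis

**17 from 16.** The O–benzyl bonds at O5 and O7 are cut last. Benzyl is preferred to methyl (not distinguishable from the ring B ethers), to acyl (lost under the carbonate conditions of steps 5 and 9) and to acetal groups (acid would be needed next to an electron-rich ring B). The precursor **16** differs from the target only by two robust ethers. The forward step asks only that hydrogenolysis spares the C2=C3 bond.

**16 from 15 and 14.** The O–CH3 bonds at C2' and C5' are cut and two hydrogens removed, which unmasks ring B as hydroquinone **15** and then as the 2,3-dimethoxy-1,4-benzoquinone **14**. These two methyl groups are the only ones not delivered by squarate, and cutting them rather than the 3'- and 4'-methyls exposes the quinone that a ring expansion can deliver. The forward steps ask for fast reduction and methylation, because **15** reoxidises in air.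

**14 from 11 (key disconnection).** The C1'–C2' bond of the quinone is cut and the hydrogen on C6' is returned to the oxygen on C5', which contracts ring B to the four-membered ring of **11**. In the forward sense **11** should open thermally to vinylketene **12**, close to diradical **13** and collapse to **14**. The neighbouring cut, the C2–C1' bond between a chromone and a prefabricated aryl metal, would presuppose the pentasubstituted arene. The chosen cut instead places each ring B oxygen by construction from the symmetrical **9** and removes a whole aromatic ring from the problem. The forward reaction must open with the hydroxyl outward and close six-membered, not five-membered.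

**11 from 8 and 9.** The bond between the alkyne carbon and the carbinol carbon is cut, giving lithium acetylide **10** (from terminal alkyne **8**) and **9**. Because the two carbonyls of **9** are equivalent, no regiochemical question arises, and the problem falls into a commercial four-carbon piece and a simple 2-ethynylchromone. Forming the alkyne–chromone bond by cross-coupling instead would need a benzyl-protected 2-halochromone that is not readily made, and a warm coupling could trigger the rearrangement early. The forward step asks for deprotonation of **8** without attack on the pyrone and for 1,2-addition at low temperature.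

**8 from 7, 6 and 5.** The terminal alkyne carbon is removed (one-carbon homologation of aldehyde **7**), and the oxidation level is traced back through alcohol **6** to ester **5**. Bringing the alkyne in during chromone formation from an alkynoic acid derivative would create an alkynyl 1,3-diketone that can close to a γ-pyrone instead of the chromone. The ester route avoids this at the price of two redox steps and leads to a classical chromone-2-carboxylate. The forward steps ask for selective reduction of the C2 ester beside the C4 carbonyl and for a homologation under weakly basic conditions.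

**5 from 2 and 3.** Ring C is opened at C2–C3 (Claisen bond) and O1–C2 (cyclodehydration), giving acetophenone **2** and diethyl oxalate **3** through diketo ester **4**. Only **2** is enolisable, so the crossed condensation is unambiguous, and both pieces are far simpler than the bicycle. The cyclisation acid must be mild enough for the 5-O-benzyl ether.

**2 from 1.** Two O–benzyl bonds are cut to 2',4',6'-trihydroxyacetophenone **1**, a commercial compound. The forward reaction relies on the last ortho hydroxyl being hydrogen-bonded to the acetyl group, so that it stays free to become O1.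

## Roads not taken

Alternative 1: The cut is C4a–C5 of ring A. Methyl (E)-3,5,7-trioxo-9-(2,3,4,5-tetramethoxyphenyl)non-8-enoate A1 would undergo base-mediated Claisen cyclisation, C6 attacking the ester carbon C1. The product is the chalcone (E)-1-(2,4,6-trihydroxyphenyl)-3-(2,3,4,5-tetramethoxyphenyl)prop-2-en-1-one A2, and A2 would then be closed oxidatively to **17**.
- Merits: ring A appears with its three oxygens free and correctly placed, so no protecting groups are needed, and the step mirrors the biosynthesis.
- Weak points: A1 is a sensitive triketo ester that must be assembled by polyanion acylation beside an enone acceptor. A1 can also cyclise by aldol attack of C2 on C7 or lactonise to a 4-hydroxy-2-pyrone instead of the C6-to-C1 Claisen mode. A2 with a free phloroglucinol ring tends to close to the flavanone and to be halogenated or over-oxidised during dehydrogenation.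
- Comparison: the protecting-group economy is better than in the chosen plan. However, this road builds the ring that commerce supplies and leaves the difficult ring B to a prefabricated tetramethoxyaryl unit. The chosen plan constructs ring B itself.

Alternative 2: The cuts are C3–C4 and O1–C8a. The lithium enolate of 1-(2,3,4,5-tetramethoxyphenyl)ethanone A3 would be C-acylated by 2,4,6-trifluorobenzoyl chloride A4. The diketone enolate oxygen would then displace an ortho fluoride to give 5,7-difluoro-2',3',4',5'-tetramethoxyflavone A5, and both remaining fluorides of A5 would have to be exchanged for oxygen and unmasked.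
- Merits: it is short and convergent, ring C closure by fluoride displacement is dependable, and the symmetry of A4 removes any regiochemical question on ring A.
- Weak points: A3 again presupposes the pentasubstituted ring B. The two late displacements on A5 (one ortho, one para to the carbonyl) use strong oxygen nucleophiles on a pyrone that such nucleophiles can open at C2, and the introduced oxygens need a further deprotection.
- Comparison: this road is clearly shorter than the ten steps of the chosen plan. Against that, the chosen plan creates the ring B oxygenation pattern from one cheap symmetrical reagent, delivers the 2'- and 5'-oxygens differentiated from the 3'- and 4'-oxygens, and never exposes the chromone to hot alkoxide.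

Alternative 3: The cuts are C4a–C4, C4–C3 and O1–C2. 3,5-Bis(benzyloxy)-2-iodophenol A6, carbon monoxide A7 and 1-ethynyl-2,3,4,5-tetramethoxybenzene A8 would be joined under PdCl2(PPh3)2 catalysis in Et2NH. The product is 5,7-bis(benzyloxy)-2',3',4',5'-tetramethoxyflavone A9, and A9 is the same compound as **16**, one hydrogenolysis from **17**.
- Merits: one step forms ring C from three components, and convergence is the highest of all the plans.
- Weak points: A6 needs a regioselective iodination between a hydroxyl and a benzyloxy group on a ring with three activated positions. Its doubly ortho-substituted C–I bond is slow in oxidative addition and CO insertion, so direct coupling without A7 competes. The intermediate ynone can close 5-exo to an aurone instead of 6-endo. A8 again requires the pentasubstituted arene plus an alkyne installation.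
- Comparison: in the longest linear sequence this road is better than the chosen plan. The chosen plan answers with a route free of regiochemical questions, three commodity starting materials, and a ring B that is made, not assumed.

Key step: step 7

Assumption: commercial **1** (often the monohydrate) is dried before use; **11** is made and used as the racemate, since its only stereocenter becomes an sp2 carbon of ring B in step 7.

## Route

Step 1
Reactants: 1 2',4',6'-trihydroxyacetophenone
Product: 2 1-[2,4-bis(benzyloxy)-6-hydroxyphenyl]ethan-1-one
Conditions: BnBr (2.05 equiv), K2CO3 (2.2 equiv), DMF, 0 °C to rt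
Reagents that add atoms: benzyl bromide, BrCc1ccccc1
Why: Williamson etherification; the para hydroxyl and one of the two equivalent ortho hydroxyls should be alkylated, while the remaining ortho hydroxyl is held in a hydrogen bond to the acetyl carbonyl and stays free to become O1.

Step 2
Reactants: 2 1-[2,4-bis(benzyloxy)-6-hydroxyphenyl]ethan-1-one; 3 diethyl oxalate
Product: 5 ethyl 5,7-bis(benzyloxy)-4-oxo-4H-chromene-2-carboxylate, via diketo ester 4 (not isolated)
Conditions: NaOEt (3 equiv), EtOH–THF, 60 °C; then HCl in EtOH to pH 1–2, 60 °C, short reaction time
Reagents that add atoms: none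
Why: Crossed Claisen condensation of the methyl ketone enolate with the non-enolisable diester, then acid-catalysed cyclodehydration (the classical chromone-2-carboxylate synthesis); brief, dilute ethanolic acid is chosen so that the 5-O-benzyl ether should survive.

Step 3
Reactants: 5 ethyl 5,7-bis(benzyloxy)-4-oxo-4H-chromene-2-carboxylate
Product: 6 5,7-bis(benzyloxy)-2-(hydroxymethyl)-4H-chromen-4-one
Conditions: NaBH4 (1.5 equiv), EtOH–THF, 0 °C
Reagents that add atoms: none
Why: Chemoselective borohydride reduction; the C2 ester is activated by the electron-poor pyrone, whereas the C4 carbonyl is a vinylogous ester and should not be reduced at 0 °C, and benzyl ethers are inert.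

Step 4
Reactants: 6 5,7-bis(benzyloxy)-2-(hydroxymethyl)-4H-chromen-4-one
Product: 7 5,7-bis(benzyloxy)-4-oxo-4H-chromene-2-carbaldehyde
Conditions: Dess–Martin periodinane (1.2 equiv), CH2Cl2, rt
Reagents that add atoms: none
Why: Dess–Martin oxidation of a primary allylic-type alcohol to the aldehyde under neutral, non-aqueous conditions, which avoids over-oxidation and hydration of the electron-poor aldehyde.

Step 5
Reactants: 7 5,7-bis(benzyloxy)-4-oxo-4H-chromene-2-carbaldehyde
Product: 8 5,7-bis(benzyloxy)-2-ethynyl-4H-chromen-4-one
Conditions: dimethyl (1-diazo-2-oxopropyl)phosphonate (1.3 equiv), K2CO3 (2 equiv), MeOH–THF, 0 °C to rt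
Reagents that add atoms: dimethyl (1-diazo-2-oxopropyl)phosphonate (Ohira–Bestmann reagent), CC(=O)C(=[N+]=[N-])P(=O)(OC)OC
Why: Seyferth–Gilbert homologation in the Ohira–Bestmann variant; the diazomethylphosphonate anion made in the flask olefinates the aldehyde and loss of N2 with 1,2-hydrogen shift gives the terminal alkyne, the mild carbonate base and low temperature being chosen to spare the pyrone ring.

Step 6
Reactants: 8 5,7-bis(benzyloxy)-2-ethynyl-4H-chromen-4-one; 9 dimethyl squarate
Product: 11 4-{[5,7-bis(benzyloxy)-4-oxo-4H-chromen-2-yl]ethynyl}-4-hydroxy-2,3-dimethoxycyclobut-2-en-1-one (racemic), via lithium acetylide 10 (not isolated)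
Conditions: LiN(SiMe3)2 (1.05 equiv), THF, −78 °C, 8 added to the base; then 9 (1.1 equiv), −78 °C; aq NH4Cl quench at −78 °C
Reagents that add atoms: none
Why: 1,2-Addition of a lithium acetylide to one of the two equivalent carbonyls of a squarate ester, the standard entry to Moore substrates; the hindered amide should deprotonate the conjugation-acidified alkyne C–H at −78 °C faster than it adds to the pyrone, and the carbinol carbon is formed racemic, which does not matter because it becomes sp2 in step 7.

Step 7
Reactants: 11 4-{[5,7-bis(benzyloxy)-4-oxo-4H-chromen-2-yl]ethynyl}-4-hydroxy-2,3-dimethoxycyclobut-2-en-1-one (racemic)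
Product: 14 2-[5,7-bis(benzyloxy)-4-oxo-4H-chromen-2-yl]-5,6-dimethoxycyclohexa-2,5-diene-1,4-dione, via vinylketene 12 (not isolated), via aryl–oxyl diradical 13 (not isolated)
Conditions: toluene (degassed, 0.01 M), 110 °C, Ar
Reagents that add atoms: none
Why: This is a Moore rearrangement, known for 4-alkynyl-4-hydroxycyclobutenones made from squarate esters, which give 2,3-dialkoxy-5-substituted 1,4-benzoquinones. Heating cleaves the C1–C4 bond of the cyclobutenone in a conrotatory four-electron electrocyclic opening in which the hydroxyl donor rotates outward, so that vinylketene 12 has the alkyne cis to the ketene. The electrophilic ketene carbon then bonds to the distal alkyne carbon, the one bearing the chromone, in a 6-endo-dig closure that forms the C1'–C2' bond and ring B as diradical 13, an aryl σ-radical next to a phenoxyl. Transfer of the hydroxyl hydrogen to the σ-radical carbon creates C6'–H and the second carbonyl of quinone 14. No stereocenter is formed, and the racemic carbinol center of 11 is destroyed. The selectivity needed is six-membered closure over 5-exo-dig closure at the proximal alkyne carbon, which would give a 2-alkylidenecyclopentene-1,3-dione and is favoured by substituents that stabilise an exocyclic vinyl radical. Two features of 11 should secure it: the free hydroxyl, which quenches 13 at once, and the acceptor character of the chromon-2-yl group, a vinylogous acyl substituent that polarises the alkyne so that its distal carbon is the more electron-rich one and matches the ketene carbon, unlike donor aryl or alkoxy groups. High dilution in degassed solvent should suppress bimolecular trapping of 12 and 13.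

Step 8
Reactants: 14 2-[5,7-bis(benzyloxy)-4-oxo-4H-chromen-2-yl]-5,6-dimethoxycyclohexa-2,5-diene-1,4-dione
Product: 15 5,7-bis(benzyloxy)-2-(2,5-dihydroxy-3,4-dimethoxyphenyl)-4H-chromen-4-one
Conditions: Na2S2O4 (excess), EtOAc–H2O, rt, Ar; crude product used at once
Reagents that add atoms: none
Why: Two-electron reduction of an electron-poor quinone by dithionite in a two-phase system; the pyrone carbonyl and benzyl ethers are untouched, and the hydroquinone is kept under argon because it reoxidises in air.

Step 9
Reactants: 15 5,7-bis(benzyloxy)-2-(2,5-dihydroxy-3,4-dimethoxyphenyl)-4H-chromen-4-one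
Product: 16 5,7-bis(benzyloxy)-2-(2,3,4,5-tetramethoxyphenyl)-4H-chromen-4-one
Conditions: MeI (excess), K2CO3, DMF, rt to 40 °C, Ar
Reagents that add atoms: iodomethane, CI
Why: Williamson methylation of both phenols; carbonate in a dipolar aprotic solvent should not open the pyrone, and all other oxygens are already ethers.

Step 10
Reactants: 16 5,7-bis(benzyloxy)-2-(2,3,4,5-tetramethoxyphenyl)-4H-chromen-4-one
Product: 17 5,7-dihydroxy-2-(2,3,4,5-tetramethoxyphenyl)-4H-chromen-4-one (5,7-dihydroxy-2',3',4',5'-tetramethoxyflavone)
Conditions: H2 (1 atm), 10% Pd/C, EtOAc–MeOH, rt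
Reagents that add atoms: none
Why: Hydrogenolysis of the two benzyl aryl ethers over palladium on carbon, a standard last step in flavone synthesis; aryl methyl ethers are inert and the C2=C3 bond of the pyrone should remain if the reaction is stopped after uptake of two equivalents of hydrogen.

## Compound list

1 | 2',4',6'-trihydroxyacetophenone | CC(=O)c1c(O)cc(O)cc1O | starting material
2 | 1-[2,4-bis(benzyloxy)-6-hydroxyphenyl]ethan-1-one | CC(=O)c1c(O)cc(OCc2ccccc2)cc1OCc1ccccc1 | intermediate
3 | diethyl oxalate | CCOC(=O)C(=O)OCC | starting material
4 | ethyl 4-[2,4-bis(benzyloxy)-6-hydroxyphenyl]-2,4-dioxobutanoate | CCOC(=O)C(=O)CC(=O)c1c(O)cc(OCc2ccccc2)cc1OCc1ccccc1 | intermediate (not isolated)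
5 | ethyl 5,7-bis(benzyloxy)-4-oxo-4H-chromene-2-carboxylate | CCOC(=O)c1cc(=O)c2c(OCc3ccccc3)cc(OCc3ccccc3)cc2o1 | intermediate
6 | 5,7-bis(benzyloxy)-2-(hydroxymethyl)-4H-chromen-4-one | OCc1cc(=O)c2c(OCc3ccccc3)cc(OCc3ccccc3)cc2o1 | intermediate
7 | 5,7-bis(benzyloxy)-4-oxo-4H-chromene-2-carbaldehyde | O=Cc1cc(=O)c2c(OCc3ccccc3)cc(OCc3ccccc3)cc2o1 | intermediate
8 | 5,7-bis(benzyloxy)-2-ethynyl-4H-chromen-4-one | C#Cc1cc(=O)c2c(OCc3ccccc3)cc(OCc3ccccc3)cc2o1 | intermediate
9 | dimethyl squarate (3,4-dimethoxycyclobut-3-ene-1,2-dione) | COC1=C(OC)C(=O)C1=O | starting material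
10 | lithium {[5,7-bis(benzyloxy)-4-oxo-4H-chromen-2-yl]ethynide} | [Li]C#Cc1cc(=O)c2c(OCc3ccccc3)cc(OCc3ccccc3)cc2o1 | intermediate (not isolated)
11 | 4-{[5,7-bis(benzyloxy)-4-oxo-4H-chromen-2-yl]ethynyl}-4-hydroxy-2,3-dimethoxycyclobut-2-en-1-one (racemic) | COC1=C(OC)C(O)(C#Cc2cc(=O)c3c(OCc4ccccc4)cc(OCc4ccccc4)cc3o2)C1=O | intermediate
12 | (3Z)-6-[5,7-bis(benzyloxy)-4-oxo-4H-chromen-2-yl]-4-hydroxy-2,3-dimethoxyhexa-1,3-dien-5-yn-1-one (vinylketene) | COC(=C=O)/C(OC)=C(/O)C#Cc1cc(=O)c2c(OCc3ccccc3)cc(OCc3ccccc3)cc2o1 | intermediate (not isolated)
13 | 6-[5,7-bis(benzyloxy)-4-oxo-4H-chromen-2-yl]-4-hydroxy-2,3-dimethoxyphenoxyl-5-yl diradical (oxyl radical on the former ketene carbon, σ-radical on the carbon that becomes C6') | COc1c(OC)c(O)[c]c(-c2cc(=O)c3c(OCc4ccccc4)cc(OCc4ccccc4)cc3o2)c1[O] | intermediate (not isolated)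
14 | 2-[5,7-bis(benzyloxy)-4-oxo-4H-chromen-2-yl]-5,6-dimethoxycyclohexa-2,5-diene-1,4-dione | COC1=C(OC)C(=O)C(c2cc(=O)c3c(OCc4ccccc4)cc(OCc4ccccc4)cc3o2)=CC1=O | intermediate
15 | 5,7-bis(benzyloxy)-2-(2,5-dihydroxy-3,4-dimethoxyphenyl)-4H-chromen-4-one | COc1c(O)cc(-c2cc(=O)c3c(OCc4ccccc4)cc(OCc4ccccc4)cc3o2)c(O)c1OC | intermediate
16 | 5,7-bis(benzyloxy)-2-(2,3,4,5-tetramethoxyphenyl)-4H-chromen-4-one | COc1cc(-c2cc(=O)c3c(OCc4ccccc4)cc(OCc4ccccc4)cc3o2)c(OC)c(OC)c1OC | intermediate
17 | 5,7-dihydroxy-2-(2,3,4,5-tetramethoxyphenyl)-4H-chromen-4-one | COc1cc(-c2cc(=O)c3c(O)cc(O)cc3o2)c(OC)c(OC)c1OC | target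

## Step count and risks

Total steps: 10. Longest linear sequence: 10 steps (from **1** to **17**); **3** and **9** are commercial.

**Step 7 (key step).** The most likely failure is closure of the ketene carbon of **12** onto the proximal alkyne carbon. This five-membered mode leads to an alkylidenecyclopentenedione, and the conjugating chromonyl group can stabilise the exocyclic vinyl radical it requires. Hydrogen abstraction from the solvent by **13** is a lesser concern.
The fallback keeps squarate as the source of ring B but puts a non-conjugating sp3 substituent on the alkyne. It sets out from **9** (and uses **2**) and comes back at **16**. Commercial 3,3-diethoxyprop-1-yne, deprotonated with n-BuLi in THF at −78 °C, is added to **9** to give racemic 4-(3,3-diethoxyprop-1-yn-1-yl)-4-hydroxy-2,3-dimethoxycyclobut-2-en-1-one F1 as the Moore substrate. Thermolysis of F1 in toluene should give 2-(diethoxymethyl)-5,6-dimethoxycyclohexa-2,5-diene-1,4-dione F2 by the same rearrangement, the acetal substituent being of the kind that favours six-membered closure. Reduction of F2 with Na2S2O4 and a dilute acid work-up gives 2,5-dihydroxy-3,4-dimethoxybenzaldehyde F3 with loss of the acetal. Methylation of F3 with MeI and K2CO3 gives 2,3,4,5-tetramethoxybenzaldehyde F4 as the ring B building block. Claisen–Schmidt condensation of F4 with **2** (KOH, EtOH) gives (E)-1-[2,4-bis(benzyloxy)-6-hydroxyphenyl]-3-(2,3,4,5-tetramethoxyphenyl)prop-2-en-1-one F5 as the chalcone. Oxidative cyclisation of F5 with catalytic I2 in DMSO at 120 °C gives **16**.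

**Step 5.** Two processes may intervene. Methoxide may add to C2 of the pyrone or to the newly formed, acceptor-activated alkyne, and the diazophosphonate anion may add as a dipole to the electron-poor C2=C3 bond instead of olefinating the aldehyde.
The fallback replaces the diazo homologation by olefination and elimination without alkoxide. It sets out from **7** and comes back at **8**. CBr4 and PPh3 in CH2Cl2 convert **7** into 5,7-bis(benzyloxy)-2-(2,2-dibromoethenyl)-4H-chromen-4-one F6 by Corey–Fuchs olefination. Hydrogenolysis of the trans bromide of F6 with Bu3SnH and catalytic Pd(PPh3)4 gives 5,7-bis(benzyloxy)-2-[(Z)-2-bromoethenyl]-4H-chromen-4-one F7 as the single bromoalkene. Anti-elimination of HBr from F7 with Bu4NF·3H2O in DMF gives **8**.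

**Step 6.** The amide base or the acetylide may add in conjugate fashion to the pyrone or to neutral **8**, giving oligomers. Alternatively the stabilised acetylide may add so slowly that warming is needed and the alkoxide fragments.
The fallback generates the nucleophile by halogen–metal exchange instead of deprotonation. It sets out from **8** and comes back at **11**. N-Iodosuccinimide with catalytic AgNO3 in acetone converts **8** into 5,7-bis(benzyloxy)-2-(iodoethynyl)-4H-chromen-4-one F8 under neutral conditions. Exchange of F8 with i-PrMgCl·LiCl in THF at −78 °C gives chlorido{[5,7-bis(benzyloxy)-4-oxo-4H-chromen-2-yl]ethynyl}magnesium F9 at once and in the absence of any acidic alkyne. Addition of F9 to **9** and a cold NH4Cl quench give **11**.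

**Step 1.** Alkylation may run on to the chelated hydroxyl, and C-benzylation of the electron-rich phloroglucinol nucleus may compete, giving mixtures.
The fallback alkylates exhaustively and then removes one group selectively. It sets out from **1** and comes back at **2**. Excess BnBr and K2CO3 in DMF at 80 °C give 1-[2,4,6-tris(benzyloxy)phenyl]ethan-1-one F10 as the fully protected ketone. Chelation-directed cleavage of one ortho benzyl ether of F10 with BCl3 (1 equiv) in CH2Cl2 at −78 °C gives **2**.

## Further compounds

F1 | step 7 | 4-(3,3-diethoxyprop-1-yn-1-yl)-4-hydroxy-2,3-dimethoxycyclobut-2-en-1-one (racemic) | CCOC(OCC)C#CC1(O)C(OC)=C(OC)C1=O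
F2 | step 7 | 2-(diethoxymethyl)-5,6-dimethoxycyclohexa-2,5-diene-1,4-dione | CCOC(OCC)C1=CC(=O)C(OC)=C(OC)C1=O
F3 | step 7 | 2,5-dihydroxy-3,4-dimethoxybenzaldehyde | COc1c(O)cc(C=O)c(O)c1OC
F4 | step 7 | 2,3,4,5-tetramethoxybenzaldehyde | COc1cc(C=O)c(OC)c(OC)c1OC
F5 | step 7 | (E)-1-[2,4-bis(benzyloxy)-6-hydroxyphenyl]-3-(2,3,4,5-tetramethoxyphenyl)prop-2-en-1-one | COc1cc(/C=C/C(=O)c2c(O)cc(OCc3ccccc3)cc2OCc2ccccc2)c(OC)c(OC)c1OC
F6 | step 5 | 5,7-bis(benzyloxy)-2-(2,2-dibromoethenyl)-4H-chromen-4-one | BrC(Br)=Cc1cc(=O)c2c(OCc3ccccc3)cc(OCc3ccccc3)cc2o1
F7 | step 5 | 5,7-bis(benzyloxy)-2-[(Z)-2-bromoethenyl]-4H-chromen-4-one | Br/C=C\c1cc(=O)c2c(OCc3ccccc3)cc(OCc3ccccc3)cc2o1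
F8 | step 6 | 5,7-bis(benzyloxy)-2-(iodoethynyl)-4H-chromen-4-one | IC#Cc1cc(=O)c2c(OCc3ccccc3)cc(OCc3ccccc3)cc2o1
F9 | step 6 | chlorido{[5,7-bis(benzyloxy)-4-oxo-4H-chromen-2-yl]ethynyl}magnesium | Cl[Mg]C#Cc1cc(=O)c2c(OCc3ccccc3)cc(OCc3ccccc3)cc2o1
F10 | step 1 | 1-[2,4,6-tris(benzyloxy)phenyl]ethan-1-one | CC(=O)c1c(OCc2ccccc2)cc(OCc2ccccc2)cc1OCc1ccccc1
A1 | alternative 1 | methyl (E)-3,5,7-trioxo-9-(2,3,4,5-tetramethoxyphenyl)non-8-enoate | COC(=O)CC(=O)CC(=O)CC(=O)/C=C/c1cc(OC)c(OC)c(OC)c1OC
A2 | alternative 1 | (E)-1-(2,4,6-trihydroxyphenyl)-3-(2,3,4,5-tetramethoxyphenyl)prop-2-en-1-one | O=C(/C=C/c1cc(OC)c(OC)c(OC)c1OC)c1c(O)cc(O)cc1O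
A3 | alternative 2 | 1-(2,3,4,5-tetramethoxyphenyl)ethanone | CC(=O)c1cc(OC)c(OC)c(OC)c1OC
A4 | alternative 2 | 2,4,6-trifluorobenzoyl chloride | O=C(Cl)c1c(F)cc(F)cc1F
A5 | alternative 2 | 5,7-difluoro-2',3',4',5'-tetramethoxyflavone | COc1cc(-c2cc(=O)c3c(F)cc(F)cc3o2)c(OC)c(OC)c1OC
A6 | alternative 3 | 3,5-bis(benzyloxy)-2-iodophenol | Oc1cc(OCc2ccccc2)cc(OCc2ccccc2)c1I
A7 | alternative 3 | carbon monoxide | [C-]#[O+]
A8 | alternative 3 | 1-ethynyl-2,3,4,5-tetramethoxybenzene | C#Cc1cc(OC)c(OC)c(OC)c1OC
A9 | alternative 3 | 5,7-bis(benzyloxy)-2',3',4',5'-tetramethoxyflavone (identical with 16) | COc1cc(-c2cc(=O)c3c(OCc4ccccc4)cc(OCc4ccccc4)cc3o2)c(OC)c(OC)c1OC
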